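**Retrosynthetic overview**

1. Feature: ring A (C1–C5, C10) holds C19 on C4 and C6 on C5 cis to each other, with the C4 methyl (C18) and H5 on the opposite face, which is the substitution pattern of citraconic anhydride. C10 carries two one-carbon oxygenated arms (C20, later the lactone OCH2, and C9, later the ring C methine) that can begin as identical CH2O groups.
2. Key disconnection: ring A by Diels–Alder union (C5–C10 and C3–C4) of citraconic anhydride with a 2-silyloxydiene whose C10 terminus is C5 of a 1,3-dioxane. The CH2OH cis to C6 then opens the anhydride (C6/C20 γ-lactone), which fixes C10 and tells C19, C9 and C20 apart.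
3. C19 acid and C1 ketone are reduced and acetylated; the γ-lactone is reduced (C6–OH silylated, C20–OH freed); a C20 malonate and the C9 aldehyde close the unsaturated δ-lactone (C7, C8) by Knoevenagel condensation.
4. Ring C by Diels–Alder addition of butadiene to C8=C9 (sets C8 and C9); ring D by 5-exo vinyl-radical closure C16→C13 from a C15 propargylic alcohol; oxidation to the enone and C6 desilylation finish.
5. Ring order: A, temporary γ-lactone, δ-lactone, C, D.

Key step: step 5

Remarks on the chemistry (assumptions):
- Atoms carry ent-kaurane numbers. The α-face of ring A is the face bearing C19, C6 and C20; the β-face bears the C4 methyl (C18) and H5.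
- The sense of induction of the chiral Lewis acid in step 5 cannot be predicted with confidence. The (S)-catalyst is written; its antipode is used if the induction proves opposite.

**Route**

Step 1
Reactants: 1 (2,2-dimethyl-1,3-dioxan-5-yl)methanol
Product: 2 2,2-dimethyl-1,3-dioxane-5-carbaldehyde
Conditions: (COCl)2, DMSO, CH2Cl2, −78 °C; Et3N, −78 → 0 °C
Reagents that add atoms: none
Why: Swern oxidation of the primary alcohol should stop at the aldehyde, and the low temperature and amine base leave the acetonide and the β-alkoxy aldehyde intact; no stereocentre is formed.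

Step 2
Reactants: 2 2,2-dimethyl-1,3-dioxane-5-carbaldehyde; 3 vinylmagnesium bromide
Product: 4 1-(2,2-dimethyl-1,3-dioxan-5-yl)prop-2-en-1-ol
Conditions: THF, −78 → 0 °C; aq. NH4Cl
Reagents that add atoms: none
Why: Grignard addition to the aldehyde should give the allylic alcohol as a racemate, which does not matter because the carbinol centre is oxidised in step 3.

Step 3
Reactants: 4 1-(2,2-dimethyl-1,3-dioxan-5-yl)prop-2-en-1-ol
Product: 5 1-(2,2-dimethyl-1,3-dioxan-5-yl)prop-2-en-1-one
Conditions: DMP, NaHCO3, CH2Cl2, 0 °C → rt
Reagents that add atoms: none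
Why: Dess–Martin oxidation of the allylic alcohol under buffered, non-nucleophilic conditions should give the vinyl ketone without conjugate addition or acetonide loss, and removes the racemic centre.

Step 4
Reactants: 5 1-(2,2-dimethyl-1,3-dioxan-5-yl)prop-2-en-1-one
Product: 6 5-[1-(tert-butyldimethylsilyloxy)allylidene]-2,2-dimethyl-1,3-dioxane
Conditions: TBSOTf, Et3N, CH2Cl2, −78 → 0 °C
Reagents that add atoms: tert-butyldimethylsilyl trifluoromethanesulfonate CC(C)(C)[Si](C)(C)OS(=O)(=O)C(F)(F)F
Why: Soft enolisation (silyl triflate and amine) of the only enolisable position, C10–H, should give the cross-conjugated 2-silyloxydiene without β-elimination of the ring oxygens; the C10 terminus bears two identical CH2O groups, so no alkene geometry or stereocentre arises.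

Step 5
Reactants: 6 5-[1-(tert-butyldimethylsilyloxy)allylidene]-2,2-dimethyl-1,3-dioxane; 7 citraconic anhydride
Product: 8 spiro-dioxane ring A anhydride
Conditions: (S)-3,3-diphenyl-1-(o-tolyl)tetrahydro-1H,3H-pyrrolo[1,2-c][1,3,2]oxazaborole (20 mol %), Tf2NH (16 mol %), CH2Cl2, −40 → −20 °C
Reagents that add atoms: none
Why: Proposed new method: the chiral oxazaborolidinium Lewis acid is expected to bind one anhydride carbonyl of 7, lower its LUMO and shield one π-face, so that the s-cis diene 6 adds in an asynchronous, Mukaiyama–Michael-like concerted [4+2]; catalytic enantiocontrol with a cyclic anhydride as dienophile is not established, and the closest known types are thermal cycloadditions of 2-silyloxydienes to cyclic anhydrides, Lewis-acid-promoted cycloadditions of 1,1-disubstituted 2-silyloxydienes, and chiral-Lewis-acid-catalysed Diels–Alder reactions of maleimides and quinones. Ring A (C10, C1, C2, C3, C4, C5) closes as a cyclohexene in intermolecular [4+2] mode by forming C5–C10 and C3–C4, leaving C1 as an enol silane. C4 and C5 are the only new stereocentres: their cis relation (C19 and C6 on the α-face, C18 and H5 on the β-face) is copied from the cis-alkene of 7 by suprafacial addition, and their absolute sense comes from the face left open by the catalyst. Regioselectivity is needed and the substrate secures it: the nucleophilic enol-silane terminus C10 attacks the unsubstituted, methacrylate-like C5, whereas the alternative would join two fully substituted carbons (C10 and C4). Endo/exo selectivity is not needed, because C10 carries two identical CH2O arms inside the dioxane and both transition states give the same compound.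

Step 6
Reactants: 8 spiro-dioxane ring A anhydride
Product: 10 keto lactone acid, via keto diol anhydride 9 (not isolated)
Conditions: TsOH·H2O (0.2 equiv), H2O (3 equiv), MeCN, 0 °C → rt
Reagents that add atoms: none
Why: Acid hydrolysis of the enol silane and the acetonide is followed by intramolecular alcoholysis of the anhydride (5-exo-trig acyl substitution), in which only the arm cis to C6 can close a cis-fused γ-lactone onto C6 without over-puckering ring A beside the flattened anhydride fusion, and attack on C19 would need a bridged six-membered transition state; this sets C10 (C20 on the α-face in the lactone, C9 on the β-face as a free alcohol) and releases C19 as the acid.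

Step 7
Reactants: 10 keto lactone acid
Product: 12 C9 silyl ether keto lactone acid, via bis-silyl derivative 11 (not isolated)
Conditions: TBSCl, imidazole, DMF, rt; then aq. citric acid, THF, rt
Reagents that add atoms: tert-butyldimethylsilyl chloride CC(C)(C)[Si](C)(C)Cl
Why: Silylation masks the only hydroxyl (C9) so that it stays distinct from the C19 and C20 hydroxyls made later, and the silyl ester formed alongside is hydrolysed in the acidic wash; no stereocentre is touched.

Step 8
Reactants: 12 C9 silyl ether keto lactone acid
Product: 13 1α,19-diol γ-lactone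
Conditions: BH3·SMe2, THF, 0 °C → rt; MeOH
Reagents that add atoms: none
Why: Borane reduces the carboxylic acid (through the acyloxyborane) and the ketone but should spare the hindered γ-lactone; at C1 hydride is expected to add axially from the β-face, anti to the axial C20 on the neighbouring quaternary C10, giving the equatorial 1α-alcohol.

Step 9
Reactants: 13 1α,19-diol γ-lactone
Product: 14 1α,19-diacetate γ-lactone
Conditions: Ac2O, pyridine, DMAP (cat.), CH2Cl2, rt
Reagents that add atoms: acetic anhydride CC(=O)OC(C)=O
Why: DMAP-catalysed acylation should acetylate the secondary C1 and the neopentyl C19 hydroxyls, installing both acetates of the target with no change at any stereocentre.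

Step 10
Reactants: 14 1α,19-diacetate γ-lactone
Product: 16 C6,C20-diol diacetate, via lactol 15 (not isolated)
Conditions: bis(3-methylbutan-2-yl)borane (Sia2BH), THF, 0 °C → rt; then MeOH, CeCl3·7H2O, NaBH4, 0 °C
Reagents that add atoms: none
Why: A dialkylborane reduces a lactone to the lactol but does not reduce carboxylic esters (the selectivity used with acylated aldonolactones), and borohydride under Luche conditions then reduces the ring-opened hydroxy aldehyde near neutrality, so the acetates should survive and C6–OH and C20–OH are freed.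

Step 11
Reactants: 16 C6,C20-diol diacetate
Product: 17 C6 silyl ether C20 alcohol
Conditions: TBDPSCl (1.05 equiv), imidazole, CH2Cl2, −20 → 0 °C
Reagents that add atoms: tert-butyldiphenylsilyl chloride CC(C)(C)[Si](Cl)(c1ccccc1)c1ccccc1
Why: Silylation with a bulky chlorosilane should select the primary C6–OH on a methine carbon over the neopentyl, axial C20–OH that is flanked by the C19 acetoxymethyl group.

Step 12
Reactants: 17 C6 silyl ether C20 alcohol; 18 mono-tert-butyl malonate
Product: 19 C20 tert-butyl malonate
Conditions: DCC, CH2Cl2, 0 °C → rt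
Reagents that add atoms: none
Why: Carbodiimide esterification of a malonic half-ester runs through the acylketene and should therefore acylate the hindered neopentyl C20–OH, bringing in C7, C8 and C15.

Step 13
Reactants: 19 C20 tert-butyl malonate
Product: 20 C9 alcohol malonate
Conditions: CSA (0.1 equiv), MeOH–CH2Cl2 (1:1), 0 °C
Reagents that add atoms: none
Why: Acid-catalysed methanolysis cleaves a primary TBS ether much faster than the TBDPS ether, and the product is oxidised at once in step 14 to forestall a 1,3-acyl shift between the two C10 arms.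

Step 14
Reactants: 20 C9 alcohol malonate
Product: 21 C9 aldehyde malonate
Conditions: DMP, NaHCO3, CH2Cl2, 0 °C → rt
Reagents that add atoms: none
Why: Dess–Martin oxidation of the neopentyl primary alcohol should give the non-enolisable C9 aldehyde under neutral conditions that leave the esters and silyl ether alone.

Step 15
Reactants: 21 C9 aldehyde malonate
Product: 22 spiro unsaturated δ-lactone ester
Conditions: piperidine (0.2 equiv), AcOH (0.2 equiv), 4 Å MS, toluene, 60 °C
Reagents that add atoms: none
Why: Intramolecular Knoevenagel condensation of the malonate methylene (C8) with the C9 aldehyde closes a six-membered ring, which fixes the alkene geometry with the lactone carbonyl C7 cis to C10 and the tert-butyl ester trans.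

Step 16
Reactants: 22 spiro unsaturated δ-lactone ester; 23 buta-1,3-diene
Product: 24 ring C adduct tert-butyl ester
Conditions: ZnCl2 (1.5 equiv), CH2Cl2, 0 °C → rt, sealed tube, excess 23
Reagents that add atoms: none
Why: Lewis-acid-promoted Diels–Alder addition to the chelated alkylidene 1,3-dicarbonyl is suprafacial, so ring C is cis-fused to the lactone with the ester (future C15) cis to H9, and the diene should approach the lactone face on the C1 side, away from C5 with its C6 silyloxymethyl and the axial C19 acetoxymethyl, which sets C9 and C8.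

Step 17
Reactants: 24 ring C adduct tert-butyl ester
Product: 25 C15 carboxylic acid
Conditions: TFA–CH2Cl2 (1:4), 0 °C
Reagents that add atoms: none
Why: Acidolysis of the tert-butyl ester (loss of isobutene) should free the C15 acid while the acetates, the lactone and the TBDPS ether survive the short, cold exposure.

Step 18
Reactants: 25 C15 carboxylic acid
Product: 27 C15 aldehyde, via acid chloride 26 (not isolated)
Conditions: (COCl)2, DMF (cat.), CH2Cl2, 0 °C → rt; evaporate; LiAlH(OtBu)3, THF, −78 °C
Reagents that add atoms: none
Why: The acid chloride (no ketene is possible at the quaternary C8) is reduced by the hindered alkoxyaluminium hydride at −78 °C only as far as the aldehyde, a partial reduction that leaves lactone, acetates and alkene untouched.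

Step 19
Reactants: 27 C15 aldehyde; 28 ethynylmagnesium bromide
Product: 29 C15 propargylic alcohol
Conditions: THF, −78 → −40 °C; aq. NH4Cl
Reagents that add atoms: none
Why: Grignard addition of the acetylide to the non-enolisable aldehyde should outpace attack on the lactone and acetates at low temperature; the C15 carbinol forms as an epimer mixture that is irrelevant because it is oxidised in step 22.

Step 20
Reactants: 29 C15 propargylic alcohol
Product: 30 ring D vinylstannane
Conditions: Bu3SnH (1.5 equiv, 0.05 M), AIBN (0.2 equiv), benzene, 80 °C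
Reagents that add atoms: tributyltin hydride CCCC[SnH](CCCC)CCCC
Why: In this radical hydrostannylation–cyclisation the stannyl radical adds to the terminal alkyne carbon, the C16 vinyl radical closes 5-exo-trig onto C13 of the ring C alkene, and the C12 radical is reduced by the tin hydride before homoallyl rearrangement; C13 is set by geometry, since the C15–C16 bridge can span C8 and C13 only on the face of ring C that carries C15.

Step 21
Reactants: 30 ring D vinylstannane
Product: 31 15-hydroxy 16-methylene compound
Conditions: TsOH·H2O (1.2 equiv), CH2Cl2, 0 °C → rt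
Reagents that add atoms: none
Why: Protodestannylation by ipso protonation of the vinylstannane (β-stannyl cation) should give the exocyclic methylene without moving the double bond.

Step 22
Reactants: 31 15-hydroxy 16-methylene compound
Product: 32 C6 silyl ether of the target
Conditions: DMP, NaHCO3, CH2Cl2, 0 °C → rt
Reagents that add atoms: none
Why: Dess–Martin oxidation of the allylic alcohol gives the α-methylene ketone under neutral, non-nucleophilic conditions and erases the C15 epimer mixture.

Step 23
Reactants: 32 C6 silyl ether of the target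
Product: 33 CNP0105570.2
Conditions: HF·pyridine, pyridine, THF, 0 °C → rt
Reagents that add atoms: none
Why: Fluoride cleavage of the silyl ether in buffered, weakly acidic medium should free C6–OH while the enone, both acetates and the δ-lactone remain.

**Compound list**

1 | (2,2-dimethyl-1,3-dioxan-5-yl)methanol | CC1(C)OCC(CO)CO1 | starting material
2 | 2,2-dimethyl-1,3-dioxane-5-carbaldehyde | CC1(C)OCC(C=O)CO1 | intermediate
3 | vinylmagnesium bromide | C=C[Mg]Br | starting material
4 | 1-(2,2-dimethyl-1,3-dioxan-5-yl)prop-2-en-1-ol (racemic) | CC1(C)OCC(CO1)C(O)C=C | intermediate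
5 | 1-(2,2-dimethyl-1,3-dioxan-5-yl)prop-2-en-1-one | CC1(C)OCC(CO1)C(=O)C=C | intermediate
6 | 5-[1-(tert-butyldimethylsilyloxy)allylidene]-2,2-dimethyl-1,3-dioxane (diene C10=C1(OTBS)–C2=C3) | CC1(C)OCC(CO1)=C(O[Si](C)(C)C(C)(C)C)C=C | intermediate
7 | citraconic anhydride (3-methylfuran-2,5-dione) | CC1=CC(=O)OC1=O | starting material
8 | spiro-dioxane ring A anhydride: cyclohexene with C1(OTBS)=C2, C10 spiro to the 2,2-dimethyl-1,3-dioxane, anhydride C19(=O)–O–C6(=O) cis-fused on C4/C5 on the α-face, C4 methyl and H5 β | CC1(C)OCC2(CO1)C(O[Si](C)(C)C(C)(C)C)=CC[C@@]3(C)C(=O)OC(=O)[C@@H]23 | intermediate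
9 | keto diol anhydride: as 8 with a C1 ketone and two free CH2OH groups on C10 | OCC1(CO)C(=O)CC[C@@]2(C)C(=O)OC(=O)[C@@H]12 | intermediate
10 | keto lactone acid: C1 ketone; α-CH2O of C10 (C20) closed on C6 as a γ-lactone cis-fused at C5–C10; β-CH2OH on C10 (C9); C4 with β-methyl and α-CO2H (C19); H5 β | OC[C@]1(COC2=O)C(=O)CC[C@@](C)(C(=O)O)[C@H]12 | intermediate
11 | bis-silyl derivative of 10: C9 O-TBS ether and C19 TBS ester | CC(C)(C)[Si](C)(C)OC[C@]1(COC2=O)C(=O)CC[C@@](C)(C(=O)O[Si](C)(C)C(C)(C)C)[C@H]12 | intermediate
12 | C9 O-TBS ether of keto lactone acid 10 | CC(C)(C)[Si](C)(C)OC[C@]1(COC2=O)C(=O)CC[C@@](C)(C(=O)O)[C@H]12 | intermediate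
13 | 1α,19-diol γ-lactone: equatorial 1α-OH, C19 CH2OH, C9 OTBS, C6/C20 γ-lactone | CC(C)(C)[Si](C)(C)OC[C@]1(COC2=O)[C@@H](O)CC[C@@](C)(CO)[C@H]12 | intermediate
14 | 1α,19-diacetate γ-lactone | CC(C)(C)[Si](C)(C)OC[C@]1(COC2=O)[C@@H](OC(C)=O)CC[C@@](C)(COC(C)=O)[C@H]12 | intermediate
15 | lactol: C6 hemiacetal with O–C20 (anomer mixture), 1α,19-diacetate, C9 OTBS | CC(C)(C)[Si](C)(C)OC[C@]1(COC2O)[C@@H](OC(C)=O)CC[C@@](C)(COC(C)=O)[C@H]12 | intermediate
16 | C6,C20-diol diacetate: α-CH2OH on C5 (C6) and α-CH2OH on C10 (C20), C9 OTBS | CC(C)(C)[Si](C)(C)OC[C@]1(CO)[C@@H](OC(C)=O)CC[C@@](C)(COC(C)=O)[C@H]1CO | intermediate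
17 | C6 O-TBDPS ether with free C20–OH | CC(C)(C)[Si](C)(C)OC[C@]1(CO)[C@@H](OC(C)=O)CC[C@@](C)(COC(C)=O)[C@H]1CO[Si](c2ccccc2)(c2ccccc2)C(C)(C)C | intermediate
18 | mono-tert-butyl malonate (3-tert-butoxy-3-oxopropanoic acid) | CC(C)(C)OC(=O)CC(=O)O | starting material
19 | C20 tert-butyl malonate (C9 OTBS, C6 OTBDPS, 1α,19-diacetate) | CC(C)(C)[Si](C)(C)OC[C@]1(COC(=O)CC(=O)OC(C)(C)C)[C@@H](OC(C)=O)CC[C@@](C)(COC(C)=O)[C@H]1CO[Si](c2ccccc2)(c2ccccc2)C(C)(C)C | intermediate
20 | C9 alcohol malonate | OC[C@]1(COC(=O)CC(=O)OC(C)(C)C)[C@@H](OC(C)=O)CC[C@@](C)(COC(C)=O)[C@H]1CO[Si](c2ccccc2)(c2ccccc2)C(C)(C)C | intermediate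
21 | C9 aldehyde malonate | O=C[C@]1(COC(=O)CC(=O)OC(C)(C)C)[C@@H](OC(C)=O)CC[C@@](C)(COC(C)=O)[C@H]1CO[Si](c2ccccc2)(c2ccccc2)C(C)(C)C | intermediate
22 | spiro unsaturated δ-lactone ester: lactone C10–C20–O–C7(=O)–C8=C9 spiro at C10, CO2tBu on C8 | CC(C)(C)OC(=O)C1=C[C@]2(COC1=O)[C@@H](OC(C)=O)CC[C@@](C)(COC(C)=O)[C@H]2CO[Si](c3ccccc3)(c3ccccc3)C(C)(C)C | intermediate
23 | buta-1,3-diene | C=CC=C | starting material
24 | ring C adduct: cyclohexene (C12=C13) cis-fused to the δ-lactone at C8–C9, CO2tBu (future C15) on C8 cis to H9, C11 on the C1 side of the lactone | CC(C)(C)OC(=O)[C@]12CC=CC[C@H]1[C@]1(COC2=O)[C@@H](OC(C)=O)CC[C@@](C)(COC(C)=O)[C@H]1CO[Si](c3ccccc3)(c3ccccc3)C(C)(C)C | intermediate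
25 | C15 carboxylic acid | OC(=O)[C@]12CC=CC[C@H]1[C@]1(COC2=O)[C@@H](OC(C)=O)CC[C@@](C)(COC(C)=O)[C@H]1CO[Si](c3ccccc3)(c3ccccc3)C(C)(C)C | intermediate
26 | C15 acid chloride | ClC(=O)[C@]12CC=CC[C@H]1[C@]1(COC2=O)[C@@H](OC(C)=O)CC[C@@](C)(COC(C)=O)[C@H]1CO[Si](c3ccccc3)(c3ccccc3)C(C)(C)C | intermediate
27 | C15 aldehyde | O=C[C@]12CC=CC[C@H]1[C@]1(COC2=O)[C@@H](OC(C)=O)CC[C@@](C)(COC(C)=O)[C@H]1CO[Si](c3ccccc3)(c3ccccc3)C(C)(C)C | intermediate
28 | ethynylmagnesium bromide | C#C[Mg]Br | starting material
29 | C15 propargylic alcohol (C15 epimers) | C#CC(O)[C@]12CC=CC[C@H]1[C@]1(COC2=O)[C@@H](OC(C)=O)CC[C@@](C)(COC(C)=O)[C@H]1CO[Si](c3ccccc3)(c3ccccc3)C(C)(C)C | intermediate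
30 | ring D vinylstannane: bicyclo[3.2.1]octane with C15–OH and C16=C17H–SnBu3 (alkene isomers, C15 epimers) | CCCC[Sn](CCCC)(CCCC)C=C1C(O)[C@]23C[C@H]1CC[C@H]2[C@]1(COC3=O)[C@@H](OC(C)=O)CC[C@@](C)(COC(C)=O)[C@H]1CO[Si](c4ccccc4)(c4ccccc4)C(C)(C)C | intermediate
31 | 15-hydroxy 16-methylene compound (C15 epimers), C6 OTBDPS | C=C1C(O)[C@]23C[C@H]1CC[C@H]2[C@]1(COC3=O)[C@@H](OC(C)=O)CC[C@@](C)(COC(C)=O)[C@H]1CO[Si](c4ccccc4)(c4ccccc4)C(C)(C)C | intermediate
32 | C6 O-TBDPS ether of the target (15-oxo, 16-methylene) | C=C1C(=O)[C@]23C[C@H]1CC[C@H]2[C@]1(COC3=O)[C@@H](OC(C)=O)CC[C@@](C)(COC(C)=O)[C@H]1CO[Si](c4ccccc4)(c4ccccc4)C(C)(C)C | intermediate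
33 | CNP0105570.2 | C=C1C(=O)[C@]23C[C@H]1CC[C@H]2[C@]1(COC3=O)[C@@H](OC(C)=O)CC[C@@](C)(COC(C)=O)[C@H]1CO | target

**Step count and risks**

Total steps: 23. Longest linear sequence: 23 steps (1 to 33); compounds 3, 7, 18, 23 and 28 are bought.

Step 5 (labelled step). What may go wrong: the anhydride may bind the chiral Lewis acid weakly or at either carbonyl, giving poor enantioface discrimination; an uncatalysed background cycloaddition may compete; and the acid-labile diene may be protodesilylated or ionised at its allylic acetal oxygens. Fallback by known chemistry, setting out from 6 and 7: the uncatalysed thermal Diels–Alder reaction (toluene, 90 °C, BHT) should give the racemate, that is 8 together with its mirror image ent-8 F1. The conditions of step 6 then give the racemic keto lactone acid, 10 together with ent-10 F2. The free C19 acid is resolved by crystallising the 1-phenylethylammonium salt of 10 F3 from EtOAc–iPrOH (the enantiomer of the amine is chosen so that it is the salt of 10 that crystallises), and acidification with aq. KHSO4 returns enantiopure 10, where the route is rejoined.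

Step 16. What may go wrong: cycloaddition at the neopentyl C9 may be slow, with loss of facial selectivity at the temperature then needed, or ZnCl2 may cleave the tert-butyl ester over a long reaction. Fallback, setting out from 22: the more nucleophilic 2-(trimethylsilyloxy)buta-1,3-diene is used without Lewis acid (toluene, rt to 60 °C). Its CH2 terminus next to the silyloxy carbon should bond to C9, giving the enol trimethylsilyl ether adduct F4 with C12(OSiMe3)=C13. CsF and PhNTf2 in DME convert it into the enol triflate F5. Reduction with formate under catalysis by zerovalent palladium (Pd(OAc)2, PPh3, Bu3N, HCO2H, DMF, 60 °C) removes the triflate and gives the C12=C13 alkene, which is 24, where the route is rejoined.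

Step 10. What may go wrong: hydride transfer from the bulky borane to the hindered lactone may be incomplete, or the acetates may be lost or may migrate during the reduction. Fallback, setting out from 13, in which no acetate is yet present: iBu2AlH (CH2Cl2, −78 °C) reduces the lactone to the lactol diol F6. Ac2O, pyridine and DMAP give the lactol triacetate F7. Hydrazinium acetate in DMF removes only the anomeric acetate and gives lactol 15, where the route is rejoined at the borohydride stage of step 10.

**Further compounds**

F1 | step 5 | ent-8, mirror image of the spiro-dioxane ring A anhydride | CC1(C)OCC2(CO1)C(O[Si](C)(C)C(C)(C)C)=CC[C@]3(C)C(=O)OC(=O)[C@H]23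
F2 | step 5 | ent-10, mirror image of the keto lactone acid | OC[C@@]1(COC2=O)C(=O)CC[C@](C)(C(=O)O)[C@@H]12
F3 | step 5 | 1-phenylethylammonium salt of 10 (amine stereochemistry not shown) | OC[C@]1(COC2=O)C(=O)CC[C@@](C)(C(=O)[O-])[C@H]12.CC([NH3+])c1ccccc1
F4 | step 16 | enol trimethylsilyl ether adduct, C12(OSiMe3)=C13 | CC(C)(C)OC(=O)[C@]12CC=C(O[Si](C)(C)C)C[C@H]1[C@]1(COC2=O)[C@@H](OC(C)=O)CC[C@@](C)(COC(C)=O)[C@H]1CO[Si](c3ccccc3)(c3ccccc3)C(C)(C)C
F5 | step 16 | enol triflate, C12(OTf)=C13 | CC(C)(C)OC(=O)[C@]12CC=C(OS(=O)(=O)C(F)(F)F)C[C@H]1[C@]1(COC2=O)[C@@H](OC(C)=O)CC[C@@](C)(COC(C)=O)[C@H]1CO[Si](c3ccccc3)(c3ccccc3)C(C)(C)C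
F6 | step 10 | lactol diol: C6 hemiacetal, free 1α-OH and C19–OH, C9 OTBS | CC(C)(C)[Si](C)(C)OC[C@]1(COC2O)[C@@H](O)CC[C@@](C)(CO)[C@H]12
F7 | step 10 | lactol triacetate: anomeric C6 acetate, 1α- and 19-acetates, C9 OTBS | CC(C)(C)[Si](C)(C)OC[C@]1(COC2OC(C)=O)[C@@H](OC(C)=O)CC[C@@](C)(COC(C)=O)[C@H]12
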